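The C8–C8a bond is the disconnection on which everything rests, so that the cyclohexane ring is closed last onto a preformed N-methoxy-4-pyridone ring. The key step exploits C8a of the pyridone ring, the unsubstituted, electron-poor β-carbon of the vinylogous amide N1–C8a=C4a–C4=O. A primary C8 radical made from an alkyl iodide attacks it and the ring rearomatises, so one operation trades the C8a–H bond for the C8–C8a bond and completes the bicycle. The precursor is a monocyclic methyl 1,3-dimethoxy-4-oxopyridine-2-carboxylate bearing a (4R)-1-iodododecan-4-yl chain at C4a. C5 is set by copper-catalysed asymmetric conjugate addition.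

Key step: step 7

Remark: atom labels follow the numbering of 5,6,7,8-tetrahydroquinolin-4(1H)-one (N1, C2, C3, C4, C4a, C5 to C8, C8a) in all intermediates; with it the stereocentre C5 of the target is R.

Step 1
Reactants: 1 5-chloropent-1-ene; 2 methyl acrylate
Product: 3 methyl (2E)-6-chlorohex-2-enoate
Conditions: second-generation Grubbs catalyst (2 mol %), 2 (3 equiv), CH2Cl2, 40 °C
Reagents that add atoms: none
Why: Olefin cross-metathesis of an unhindered terminal alkene with an electron-poor acrylate should couple selectively and give the E-enoate with loss of ethylene.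

Step 2
Reactants: 3 methyl (2E)-6-chlorohex-2-enoate; 4 octylmagnesium bromide
Product: 5 methyl (3R)-3-(3-chloropropyl)undecanoate
Conditions: CuBr·SMe2 (5 mol %), Josiphos SL-J001 (6 mol %, the enantiomer that directs addition to the Re face of the β-carbon of 3), 4 (1.2 equiv), t-BuOMe, −75 °C; MeOH then aqueous NH4Cl at −75 °C
Reagents that add atoms: none
Why: Copper-catalysed asymmetric conjugate addition of a Grignard reagent to an (E)-enoate, in which the chiral ferrocenyl diphosphine on copper selects the Re face of the β-carbon and so sets the future C5 as R, while the primary chloride is inert at this temperature and the cold quench prevents alkylation of the magnesium enolate.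

Step 3
Reactants: 5 methyl (3R)-3-(3-chloropropyl)undecanoate
Product: 6 (3R)-3-(3-chloropropyl)undecanal
Conditions: i-Bu2AlH (1.05 equiv), CH2Cl2, −78 °C; aqueous potassium sodium tartrate
Reagents that add atoms: none
Why: Partial reduction of a methyl ester stops at the aluminium hemiacetal at low temperature and should release the aldehyde on work-up; the β-stereocentre is not enolisable.

Step 4
Reactants: 6 (3R)-3-(3-chloropropyl)undecanal; 7 morpholine; 8 methoxyacetyl chloride
Product: 10 (3E,4R)-4-(3-chloropropyl)-1-methoxy-3-(morpholin-4-ylmethylidene)dodecan-2-one, via morpholine enamine 9 (not isolated)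
Conditions: 7 (1.2 equiv), 4 Å molecular sieves, PhMe, 0 °C → rt; then 8 (1.1 equiv), Et3N (1.3 equiv), 0 °C → rt
Reagents that add atoms: none
Why: Stork enamine acylation, in which the (E)-enamine is acylated at its β-carbon (future C4a) and deprotonated by Et3N to the push–pull enaminone, so that the formyl carbon (future C8a) and the C4 ketone are placed regiospecifically on C4a without touching C5.

Step 5
Reactants: 10 (3E,4R)-4-(3-chloropropyl)-1-methoxy-3-(morpholin-4-ylmethylidene)dodecan-2-one; 11 dimethyl oxalate; 12 O-methylhydroxylamine hydrochloride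
Product: 14 methyl 5-[(4R)-1-chlorododecan-4-yl]-1,3-dimethoxy-4-oxo-1,4-dihydropyridine-2-carboxylate, via pyrone ester 13 (not isolated)
Conditions: LiN(i-Pr)2 (2.2 equiv), THF, −78 °C; 11 (1.5 equiv), −78 → 0 °C; CF3CO2H, rt; evaporate; then 12 (3 equiv), pyridine–EtOH, 70 °C
Reagents that add atoms: none
Why: Claisen C-acylation of the α′-enolate of the vinylogous amide (at the methoxymethyl carbon, future C3) by dimethyl oxalate and acid-induced ring closure with loss of morpholine is the standard 4-pyrone synthesis from β-amino enones, and the pyrone should then exchange ring oxygen for N–OMe by ring opening and reclosure, the C8a-centred carbon never becoming a carbanion that could attack the chloride.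

Step 6
Reactants: 14 methyl 5-[(4R)-1-chlorododecan-4-yl]-1,3-dimethoxy-4-oxo-1,4-dihydropyridine-2-carboxylate
Product: 15 methyl 5-[(4R)-1-iodododecan-4-yl]-1,3-dimethoxy-4-oxo-1,4-dihydropyridine-2-carboxylate
Conditions: NaI (5 equiv), butan-2-one, 80 °C
Reagents that add atoms: sodium iodide [Na+].[I-]
Why: Finkelstein halide exchange at the primary chloride is driven by precipitation of NaCl, and the methyl ester, both methoxy groups and the pyridone are not attacked by iodide under these conditions.

Step 7
Reactants: 15 methyl 5-[(4R)-1-iodododecan-4-yl]-1,3-dimethoxy-4-oxo-1,4-dihydropyridine-2-carboxylate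
Product: 16 methyl (5R)-1,3-dimethoxy-5-octyl-4-oxo-1,4,5,6,7,8-hexahydroquinoline-2-carboxylate
Conditions: (Me3Si)3SiH (1.3 equiv) and AIBN (1.5 equiv) added over 6 h by syringe pump, degassed PhMe (0.01 M), 100 °C
Reagents that add atoms: none
Why: Iodine abstraction by the silyl radical gives the primary C8 radical, which adds to C8a, the unsubstituted β-carbon of the vinylogous amide N1–C8a=C4a–C4=O, and the resulting C4a radical, delocalised onto the C4 carbonyl oxygen, loses the C8a hydrogen to the initiator used in excess, which restores the aromatic pyridone. The closest known reaction type is the Bu3SnH- or (Me3Si)3SiH-mediated intramolecular homolytic aromatic substitution that annulates ω-haloalkyl chains onto pyridones, quinolones and azoles. The cyclohexane ring C4a–C5–C6–C7–C8–C8a is closed in 6-endo-trig mode with respect to the C4a=C8a bond. No stereocentre is formed, and C5, set in step 2, is not activated toward deprotonation or hydrogen abstraction and should keep its R configuration. The step needs attack at C8a in preference to ipso attack at C4a and to premature reduction: the nucleophilic alkyl radical is polarity-matched with electron-poor C8a, C4a is fully substituted, and slow addition keeps the silane concentration low.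

Step 8
Reactants: 16 methyl (5R)-1,3-dimethoxy-5-octyl-4-oxo-1,4,5,6,7,8-hexahydroquinoline-2-carboxylate
Product: 17 (5R)-2-(hydroxymethyl)-1,3-dimethoxy-5-octyl-5,6,7,8-tetrahydroquinolin-4(1H)-one
Conditions: NaBH4 (3 equiv), MeOH–THF, 0 °C → rt
Reagents that add atoms: none
Why: Borohydride reduction of an ester activated by the electron-poor heteroaromatic ring (as in a picolinate) should give the primary alcohol, while the vinylogous amide carbonyl, the N–OMe bond and C5 are untouched.

Compound list
1 | 5-chloropent-1-ene | C=CCCCCl | starting material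
2 | methyl acrylate | C=CC(=O)OC | starting material
3 | methyl (2E)-6-chlorohex-2-enoate | COC(=O)/C=C/CCCCl | intermediate
4 | octylmagnesium bromide | CCCCCCCC[Mg]Br | starting material
5 | methyl (3R)-3-(3-chloropropyl)undecanoate | CCCCCCCC[C@@H](CC(=O)OC)CCCCl | intermediate
6 | (3R)-3-(3-chloropropyl)undecanal | CCCCCCCC[C@@H](CC=O)CCCCl | intermediate
7 | morpholine | C1COCCN1 | starting material
8 | methoxyacetyl chloride | COCC(=O)Cl | starting material
9 | 4-[(1E,3R)-3-(3-chloropropyl)undec-1-en-1-yl]morpholine | CCCCCCCC[C@@H](/C=C/N1CCOCC1)CCCCl | intermediate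
10 | (3E,4R)-4-(3-chloropropyl)-1-methoxy-3-(morpholin-4-ylmethylidene)dodecan-2-one | CCCCCCCC[C@@H](/C(=C\N1CCOCC1)C(=O)COC)CCCCl | intermediate
11 | dimethyl oxalate | COC(=O)C(=O)OC | starting material
12 | O-methylhydroxylamine hydrochloride | CON.Cl | starting material
13 | methyl 5-[(4R)-1-chlorododecan-4-yl]-3-methoxy-4-oxo-4H-pyran-2-carboxylate | CCCCCCCC[C@H](CCCCl)c1coc(C(=O)OC)c(OC)c1=O | intermediate
14 | methyl 5-[(4R)-1-chlorododecan-4-yl]-1,3-dimethoxy-4-oxo-1,4-dihydropyridine-2-carboxylate | CCCCCCCC[C@H](CCCCl)c1cn(OC)c(C(=O)OC)c(OC)c1=O | intermediate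
15 | methyl 5-[(4R)-1-iodododecan-4-yl]-1,3-dimethoxy-4-oxo-1,4-dihydropyridine-2-carboxylate | CCCCCCCC[C@H](CCCI)c1cn(OC)c(C(=O)OC)c(OC)c1=O | intermediate
16 | methyl (5R)-1,3-dimethoxy-5-octyl-4-oxo-1,4,5,6,7,8-hexahydroquinoline-2-carboxylate | CCCCCCCC[C@@H]1CCCc2c1c(=O)c(OC)c(C(=O)OC)n2OC | intermediate
17 | (5R)-2-(hydroxymethyl)-1,3-dimethoxy-5-octyl-5,6,7,8-tetrahydroquinolin-4(1H)-one | CCCCCCCC[C@@H]1CCCc2c1c(=O)c(OC)c(CO)n2OC | target

Total step count: 8. Longest linear sequence: 8 steps (1 → 17).

Steps most likely to fail

Step 7. The C8 radical may be quenched by hydrogen transfer before it closes the ring, the cyclised C4a radical may be reduced instead of rearomatised, or the N–O bond may be cleaved under the radical conditions. The fallback moves the ring closure to the oxygen heterocycle, where no N–O bond is present, and brings nitrogen in last. It sets out from 13, which is isolated after the CF3CO2H stage of step 5. NaI in butan-2-one at 80 °C should give methyl 5-[(4R)-1-iodododecan-4-yl]-3-methoxy-4-oxo-4H-pyran-2-carboxylate F1. Slow addition of (Me3Si)3SiH and AIBN in PhMe at 100 °C should close the ring at C8a of the pyrone to methyl (5R)-3-methoxy-5-octyl-4-oxo-5,6,7,8-tetrahydro-4H-chromene-2-carboxylate F2. Heating F2 with MeONH2·HCl in pyridine–EtOH at 80 °C exchanges the ring oxygen for N–OMe and comes back to the route at 16.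

Step 5. C-acylation at the methoxymethyl carbon may stay incomplete through proton transfer from the more acidic product, and the oxygen-to-nitrogen exchange may be sluggish because O-methylhydroxylamine is a weak nucleophile, with attack on the C2 ester competing. The fallback introduces nitrogen first and closes the ring at the C2–C3 bond. It sets out from 10. Amine exchange with MeONH2·HCl in MeOH at rt should give (3Z,4R)-4-(3-chloropropyl)-1-methoxy-3-[(methoxyamino)methylidene]dodecan-2-one F3. N-acylation with methyl chlorooxoacetate and pyridine in CH2Cl2 at 0 °C should give methyl 2-{[(1Z,3R)-3-(3-chloropropyl)-2-(methoxyacetyl)undec-1-en-1-yl](methoxy)amino}-2-oxoacetate F4. DBU in MeCN should then effect a Camps-type condensation of the C3 enolate onto the oxamate carbonyl and dehydration, which comes back to the route at 14.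

Step 4. The hindered enamine may be acylated on nitrogen, or may undergo cycloaddition with methoxyketene formed from the acid chloride and Et3N, in place of C-acylation; the aldehyde may also self-condense during enamine formation. The fallback uses a metalated imine and an ester as the acyl donor. It sets out from 6. Cyclohexylamine and 4 Å molecular sieves in CH2Cl2 should give (1E,3R)-3-(3-chloropropyl)-N-cyclohexylundecan-1-imine F5. Deprotonation with LiN(i-Pr)2 in THF at −78 °C and acylation with methyl methoxyacetate at that temperature should give (3Z,4R)-4-(3-chloropropyl)-3-[(cyclohexylamino)methylidene]-1-methoxydodecan-2-one F6. F6 is taken through the first stages of step 5 with one more equivalent of LiN(i-Pr)2 (for the N–H), dimethyl oxalate and CF3CO2H, which expels cyclohexylamine and comes back to the route at 13.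

Further compounds
F1 | step 7 | methyl 5-[(4R)-1-iodododecan-4-yl]-3-methoxy-4-oxo-4H-pyran-2-carboxylate | CCCCCCCC[C@H](CCCI)c1coc(C(=O)OC)c(OC)c1=O
F2 | step 7 | methyl (5R)-3-methoxy-5-octyl-4-oxo-5,6,7,8-tetrahydro-4H-chromene-2-carboxylate | CCCCCCCC[C@@H]1CCCc2c1c(=O)c(OC)c(C(=O)OC)o2
F3 | step 5 | (3Z,4R)-4-(3-chloropropyl)-1-methoxy-3-[(methoxyamino)methylidene]dodecan-2-one | CCCCCCCC[C@@H](/C(=C/NOC)C(=O)COC)CCCCl
F4 | step 5 | methyl 2-{[(1Z,3R)-3-(3-chloropropyl)-2-(methoxyacetyl)undec-1-en-1-yl](methoxy)amino}-2-oxoacetate | CCCCCCCC[C@@H](/C(=C/N(OC)C(=O)C(=O)OC)C(=O)COC)CCCCl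
F5 | step 4 | (1E,3R)-3-(3-chloropropyl)-N-cyclohexylundecan-1-imine | CCCCCCCC[C@@H](C/C=N/C1CCCCC1)CCCCl
F6 | step 4 | (3Z,4R)-4-(3-chloropropyl)-3-[(cyclohexylamino)methylidene]-1-methoxydodecan-2-one | CCCCCCCC[C@@H](/C(=C/NC1CCCCC1)C(=O)COC)CCCCl
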